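## Analysis of the target

The target 39 contains four guaiacyl-type arenes. Rings A and B are the α- and β-benzyl groups of a γ-butyrolactone. Ring B is fused to a dihydrofuran that carries ring C at C2 and a hydroxymethyl group at C3. Ring A carries, ortho to its free phenol, an open 1-aryl-propane-1,3-diol chain that ends in ring D.

The six stereocentres form three pairs: the lactone (3R,4R, trans), the dihydrobenzofuran (2S,3R, trans) and the diol chain (1S,2S, with carbinol oxygen and ring A anti in the zigzag drawn through CH2OH, C2, C1 and ring D). The pairs are separated by aryl–CH2 spacers, so none can control another and each needs its own source of absolute configuration.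

The sensitive groups are:
- three free phenols;
- a p-hydroxybenzylic carbinol next to the ortho-phenol of ring A, which under acid would close to a second dihydrobenzofuran;
- the C2–O1 bond of the dihydrobenzofuran, a benzylic aryl ether open to hydrogenolysis, to acid epimerisation and, once the ring C phenol is free, to base-induced opening;
- the epimerisable lactone α-centre, for which trans is the stable arrangement.

The difficulty is that two almost identical aryl–C3 units have to be built, one closed and one open, with different relative configurations, and that the last deprotections must be near neutral. The strategy rests on the connectivity at the dihydrobenzofuran: C3 is bonded to C3a of ring B and bears an oxygenated CH2, while C2 bears ring C and O1. This is the pattern left when an aryl radical ortho to a 1-arylallyl aryl ether adds to the inner alkene carbon and the outer carbon is oxygenated. C5 of ring B, para to O1, is where the lactone CH2 is attached, so a bromine there can ride through the radical step as the later handle.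

## Retrosynthetic reasoning

**39 back to 37.** The three phenols are unmasked last by hydrogenolysis (38 to 39) and the three alcohols just before by desilylation (37 to 38). Benzyl ethers are used on the phenols because a phenolic silyl ether would not survive the alkoxide of the condensation that builds the lactone. Silyl ethers are used on the alcohols so that they come off without acid.

**37 to 20 and 35.** The bond between the lactone α-carbon and the ring A benzylic CH2 is cut. This is the most convergent cut: it divides the molecule into the ring B/C lactone 20 and the ring A/D bromide 35. The forward alkylation of the enolate of 20 must occur anti to the β-substituent, which sets the α-centre from the β-centre.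

**20 to 14 and 15.** The lactone is traced through acid 18 to the arylidene half-ester 17, which comes from aldehyde 14 and succinate 15 by a Stobbe condensation. Cutting here reduces the β-stereocentre to a catalytic hydrogenation of a chelating acrylate. The half-ester keeps the two carboxyl carbons distinct, so reduction of the branched ester gives the β-benzyl lactone and not the α-benzyl one.

**14 to 10.** The formyl group of 14 replaces the bromine of 12. Bromide 12 is the silyl ether of alcohol 11, which comes from alkoxyamine 10 by cleavage of the N–O bond. The bromine is carried from the beginning so that no regioselective functionalisation of ring B is needed later.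

**10 to 8 and 9 (key disconnection).** The C3a–C3 bond and the CH2–O bond are cut. Forward, an aryl radical generated at the iodine-bearing carbon of 8 closes onto the vinyl group and the primary radical is captured by nitroxide 9. One step makes the ring, one C–C bond, one C–O bond and the C3 stereocentre, and delivers the CH2 at the alcohol oxidation level. The forward reaction has to discriminate iodine from bromine and give the trans ring.

**8 to 6 and 4.** The ether C–O bond at the stereocentre is cut. An allylic etherification of carbonate 4 by the aryloxide of 6 gives the branched ether and sets the only stereocentre of the precursor by catalyst control. Phenol 6 is the ortho-iodination product of 5, and 4 is reached from ferulic acid 1 through 2 and 3.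

**35 to 30.** Bromide 35 is traced through alcohol 34 and aldehyde 33 to aryl bromide 31, the bis-silyl ether of diol 30. The same bromine-to-formyl exchange is used as on the other fragment.

**30 to 25 and 26.** Diol 30 comes from homoallylic alcohol 28 by oxidative cleavage of the vinyl group and reduction. In 28 the bond between the two stereocentres is cut. Allylboration of aldehyde 26 by the (E)-γ-aryl allylboronate 25 gives the anti relationship through a closed chair transition state, and a chiral acid catalyst chooses the aldehyde face. An aldol route was not used because the standard auxiliary-controlled aldol gives the syn isomer.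

**25 to 21.** Boronate 25 is the cross-metathesis product of styrene 23 with allylboronate 24. Styrene 23 comes from commercial aldehyde 21 by benzylation (22) and methylenation.

## Alternatives that were turned down

**Alternative 1:** The open diol unit is cut at both aryl–carbon bonds.
- Forward step: the boronate complex formed from the (Z)-3-(silyloxy)propenyl pinacol boronate A2 and the ring D aryllithium A3 couples with the ring A aryl triflate A4 under Pd(OAc)2 and a chiral ferrocenyl bisphosphine. Migration of ring D from boron to carbon and reductive elimination of ring A give the anti boronic ester A1. Oxidation of the C–B bond would give the carbinol.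
- For: two C–C bonds and both stereocentres of the diol unit form in one catalytic step, and the anti relationship follows from the anti-periplanar migration on a (Z)-alkene. For this unit it is shorter than steps 13–17 of the chosen route and is stronger on step economy.
- Against: β-substituted alkenyl boronates are poor substrates for this coupling, the triflate A4 is flanked by an ortho-alkoxy group, and direct aryl transfer without migration competes. The step also leaves the dihydrobenzofuran and the lactone unsolved.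
- Comparison: the chosen strategy puts its one demanding step on the heterocycle, where a ring, a C–C bond and a C–O bond are made together. It pays with a longer but conventional allylboration route to the diol.

**Alternative 2:** The lactone is cut at its ring C–O bonds.
- Forward step: a Baeyer–Villiger monooxygenase with cofactor recycling inserts oxygen next to one diastereotopic CH2 of the cyclobutanone A6 and gives the (R)-β-(arylmethyl)lactone A5.
- For: the conditions are the mildest possible, the phenol and alcohol need no protection, and one step replaces steps 10–12 of the chosen route. On protecting-group economy it is stronger.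
- Against: A6 still has to be made from the aryl bromide in about three steps, so nothing is saved overall. The substrate is far larger than the 3-benzylcyclobutanones such enzymes are known to accept, and the diastereoselectivity could only be found by screening. The dihydrobenzofuran stereocentres must already be in place, so the step does not address the ring that defines the problem.
- Comparison: the chosen route sets the same centre by hydrogenation of a Stobbe half-ester, whose sense of induction is predictable, and spends its key step on the heterocycle.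

**Alternative 3:** The dihydrofuran is cut at O1–C2.
- Forward step: the diol A8, as a mixture of carbinol epimers, is treated with catalytic camphorsulfonic acid. The ring B phenol closes onto the benzylic cation and gives the trans dihydrobenzofuran A7.
- For: the closure is stereoconvergent and under thermodynamic control, so the trans ring is practically assured and the carbinol centre need not be controlled. On diastereocontrol it is stronger than the chosen radical closure, which is kinetically controlled.
- Against: A8 needs the aryl–C bond and the C3 stereocentre made beforehand by an auxiliary aldol and reduction sequence, which is longer. A7 comes out with a free ring C phenol that must be protected again.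
- Comparison: the chosen strategy makes the aryl–C3 bond, the ring and the CH2–O bond in one step, from a precursor whose single stereocentre is set by catalysis from two simple pieces.

Key step: step 6

Shorthand in names: Bn = benzyl; TBS = tert-butyldimethylsilyl; Ar(BC) = the (2S,3R)-2-[4-(benzyloxy)-3-methoxyphenyl]-3-[(TBS-oxy)methyl]-7-methoxy-2,3-dihydro-1-benzofuran-5-yl group.

Assumption: for the catalytic asymmetric steps 5, 11 and 16 the catalyst antipode written is the one expected from the sense of induction known for the closest simple substrates; if a test reaction shows the opposite sense, the mirror-image catalyst is used.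

## Route

Step 1
Reactants: 1 ferulic acid, (2E)-3-(4-hydroxy-3-methoxyphenyl)prop-2-enoic acid
Product: 2 benzyl (2E)-3-[4-(benzyloxy)-3-methoxyphenyl]prop-2-enoate
Conditions: BnBr (2.3 equiv), K2CO3, DMF, 60 °C
Reagents that add atoms: benzyl bromide, BrCc1ccccc1
Why: Williamson etherification of the phenoxide and SN2 esterification of the carboxylate run in one pot; the benzyl aryl ether is chosen because it survives the methoxide of step 10.

Step 2
Reactants: 2 benzyl (2E)-3-[4-(benzyloxy)-3-methoxyphenyl]prop-2-enoate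
Product: 3 (2E)-3-[4-(benzyloxy)-3-methoxyphenyl]prop-2-en-1-ol
Conditions: i-Bu2AlH (2.5 equiv), CH2Cl2, −78 to 0 °C; aqueous potassium sodium tartrate
Reagents that add atoms: none
Why: 1,2-Reduction of the conjugated ester by the aluminium hydride gives the allylic alcohol and leaves the alkene and the aryl benzyl ether alone; the benzyl alcohol released is removed by chromatography.

Step 3
Reactants: 3 (2E)-3-[4-(benzyloxy)-3-methoxyphenyl]prop-2-en-1-ol
Product: 4 (2E)-3-[4-(benzyloxy)-3-methoxyphenyl]prop-2-en-1-yl methyl carbonate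
Conditions: ClCO2Me, pyridine, CH2Cl2, 0 °C
Reagents that add atoms: methyl chloroformate, COC(=O)Cl
Why: Acylation of the primary alcohol; a methyl carbonate is the usual leaving group for iridium-catalysed allylic substitution because loss of CO2 makes ionisation irreversible.

Step 4
Reactants: 5 4-bromo-2-methoxyphenol
Product: 6 4-bromo-2-iodo-6-methoxyphenol
Conditions: N-iodosuccinimide (1.05 equiv), p-TsOH (10 mol %), MeCN, rt
Reagents that add atoms: N-iodosuccinimide, O=C1CCC(=O)N1I
Why: Electrophilic aromatic iodination directed by the hydroxyl group; its para position is blocked by bromine and one ortho position by methoxy, so iodine enters the remaining ortho position.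

Step 5
Reactants: 6 4-bromo-2-iodo-6-methoxyphenol; 4 (2E)-3-[4-(benzyloxy)-3-methoxyphenyl]prop-2-en-1-yl methyl carbonate
Product: 8 1-(benzyloxy)-4-[(1S)-1-(4-bromo-2-iodo-6-methoxyphenoxy)prop-2-en-1-yl]-2-methoxybenzene, via lithium 4-bromo-2-iodo-6-methoxyphenoxide 7 (not isolated)
Conditions: 6, LiN(SiMe3)2 (1.0 equiv), THF, 0 °C; then 4, [Ir(cod)Cl]2 (2 mol %), (Sa,Sc,Sc)-(1,1'-binaphthalene-2,2'-diyl) N,N-bis(1-phenylethyl)phosphoramidite (4 mol %), THF, 50 °C
Reagents that add atoms: none
Why: Iridium-catalysed asymmetric allylic etherification: the cyclometallated iridium phosphoramidite complex ionises the carbonate and the aryloxide attacks the aryl-bearing terminus of the allyl ligand, so the branched ether forms and the ligand sets the single stereocentre (S) by choosing the face of attack. A silylamide base is used because an alkyllithium would exchange the iodide.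

Step 6
Reactants: 8 1-(benzyloxy)-4-[(1S)-1-(4-bromo-2-iodo-6-methoxyphenoxy)prop-2-en-1-yl]-2-methoxybenzene; 9 TEMPO, 2,2,6,6-tetramethylpiperidin-1-oxyl
Product: 10 1-{[(2S,3R)-2-[4-(benzyloxy)-3-methoxyphenyl]-5-bromo-7-methoxy-2,3-dihydro-1-benzofuran-3-yl]methoxy}-2,2,6,6-tetramethylpiperidine
Conditions: 9 (6 equiv) and Bu3SnH (5 equiv), each added in three portions, degassed PhH (0.05 M), 70 °C
Reagents that add atoms: none
Why: The nitroxide takes hydrogen from Bu3SnH to give Bu3Sn•, which abstracts iodine from 8; the aryl σ-radical ortho to the ether oxygen adds to the inner vinyl carbon and forms the C3a–C3 bond, and the primary radical so formed is captured at carbon by a second nitroxide to form the CH2–O bond. The closest known reaction type is the tin hydride and TEMPO mediated aryl radical cyclisation with oxygen capture of 2-haloaryl allyl ethers and N-allyl anilides. The dihydrofuran ring closes in the 5-exo-trig mode. C2 is not touched and keeps the S configuration of 8. The new centre C3 is controlled by C2: in the chair-like transition state of the 5-exo closure the C2 aryl group sits pseudo-equatorial, so the CH2 group forms trans to it (3R). Iodine over bromine selectivity is needed and is secured by the much weaker C–I bond, since tin radicals abstract aryl iodine far faster than aryl bromine. Cyclisation before capture is needed and is secured by the very fast closure of 2-(allyloxy)aryl radicals against bimolecular trapping by nitroxide kept dilute through portionwise addition. Fast capture of the primary radical also prevents its reduction to a methyl group and its neophyl-type ring expansion to a chroman.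

Step 7
Reactants: 10 1-{[(2S,3R)-2-[4-(benzyloxy)-3-methoxyphenyl]-5-bromo-7-methoxy-2,3-dihydro-1-benzofuran-3-yl]methoxy}-2,2,6,6-tetramethylpiperidine
Product: 11 [(2S,3R)-2-[4-(benzyloxy)-3-methoxyphenyl]-5-bromo-7-methoxy-2,3-dihydro-1-benzofuran-3-yl]methanol
Conditions: Zn dust (excess), AcOH/THF/H2O (3:1:1), 70 °C
Reagents that add atoms: none
Why: Dissolving-metal reduction cleaves the weak N–O bond of the alkoxyamine and frees the primary alcohol; the aryl bromide, the benzyl ether and both stereocentres are not affected by zinc in acetic acid.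

Step 8
Reactants: 11 [(2S,3R)-2-[4-(benzyloxy)-3-methoxyphenyl]-5-bromo-7-methoxy-2,3-dihydro-1-benzofuran-3-yl]methanol
Product: 12 {[(2S,3R)-2-[4-(benzyloxy)-3-methoxyphenyl]-5-bromo-7-methoxy-2,3-dihydro-1-benzofuran-3-yl]methoxy}(tert-butyl)dimethylsilane, that is Ar(BC)–Br
Conditions: TBSCl, imidazole, DMF, rt
Reagents that add atoms: tert-butyldimethylsilyl chloride, C[Si](C)(Cl)C(C)(C)C
Why: Standard silylation of a primary alcohol; the alkyl silyl ether tolerates the organolithium, alkoxide and hydride steps that follow.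

Step 9
Reactants: 12 Ar(BC)–Br
Product: 14 (2S,3R)-2-[4-(benzyloxy)-3-methoxyphenyl]-3-[(TBS-oxy)methyl]-7-methoxy-2,3-dihydro-1-benzofuran-5-carbaldehyde, via aryllithium Ar(BC)–Li 13 (not isolated)
Conditions: n-BuLi (1.1 equiv), THF, −78 °C; DMF (3 equiv), −78 to 0 °C; aqueous NH4Cl
Reagents that add atoms: N,N-dimethylformamide, CN(C)C=O
Why: Bromine–lithium exchange is faster at −78 °C than deprotonation of any benzylic position, and the aryllithium is formylated by the formamide.

Step 10
Reactants: 14 Ar(BC)–CHO; 15 dimethyl succinate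
Product: 17 (3E)-4-Ar(BC)-3-(methoxycarbonyl)but-3-enoic acid, via paraconic ester lactone 16 (not isolated)
Conditions: 15 (3 equiv), NaOMe (3 equiv), MeOH, reflux; then cold 1 M HCl to pH 3
Reagents that add atoms: none
Why: Stobbe condensation: the succinate enolate adds to the aldehyde, the alkoxide lactonises onto the distal ester, and base-induced ring opening of the lactone gives the E arylidene half-ester with the conjugated carboxyl as ester and the CH2 carboxyl as acid. The ring C phenol is a benzyl ether, so methoxide cannot open the dihydrobenzofuran through a quinone methide.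

Step 11
Reactants: 17 (3E)-4-Ar(BC)-3-(methoxycarbonyl)but-3-enoic acid
Product: 18 (3R)-4-Ar(BC)-3-(methoxycarbonyl)butanoic acid
Conditions: [Rh(cod)((S,S)-Et-DuPhos)]BF4 (1 mol %), NaOMe (10 mol %), H2 (5 bar), MeOH, rt
Reagents that add atoms: none
Why: Asymmetric hydrogenation of a β-aryl itaconate half-ester: the carboxylate and the alkene chelate rhodium and the C2-symmetric bisphospholane selects the alkene face, which sets the future lactone β-centre (R). The homogeneous catalyst does not cleave benzyl ethers or the benzylic C2–O bond.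

Step 12
Reactants: 18 (3R)-4-Ar(BC)-3-(methoxycarbonyl)butanoic acid
Product: 20 (4R)-4-[Ar(BC)-methyl]oxolan-2-one, via hydroxy acid 19 (not isolated)
Conditions: LiEt3BH (3.3 equiv), THF, 0 °C to rt; aqueous NH4Cl, then citric acid to pH 4; pyridinium p-toluenesulfonate (cat.), PhMe, 50 °C
Reagents that add atoms: none
Why: The first hydride equivalent converts the acid into its carboxylate, which resists reduction, and the rest reduces the methyl ester to the primary alcohol; the γ-hydroxy acid then lactonises under mild acid that spares the silyl ether. The stereocentre is not involved.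

Step 13
Reactants: 21 5-bromo-2-hydroxy-3-methoxybenzaldehyde
Product: 22 2-(benzyloxy)-5-bromo-3-methoxybenzaldehyde
Conditions: BnBr (1.1 equiv), K2CO3, DMF, rt
Reagents that add atoms: benzyl bromide, BrCc1ccccc1
Why: Williamson etherification of the phenoxide.

Step 14
Reactants: 22 2-(benzyloxy)-5-bromo-3-methoxybenzaldehyde
Product: 23 2-(benzyloxy)-5-bromo-1-ethenyl-3-methoxybenzene
Conditions: Ph3PCH3Br (1.3 equiv), KOt-Bu (1.25 equiv), THF, 0 °C to rt
Reagents that add atoms: methyltriphenylphosphonium bromide, C[P+](c1ccccc1)(c1ccccc1)c1ccccc1.[Br-]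
Why: Wittig methylenation of an aromatic aldehyde.

Step 15
Reactants: 23 2-(benzyloxy)-5-bromo-1-ethenyl-3-methoxybenzene; 24 allylboronic acid pinacol ester
Product: 25 2-{(2E)-3-[2-(benzyloxy)-5-bromo-3-methoxyphenyl]prop-2-en-1-yl}-4,4,5,5-tetramethyl-1,3,2-dioxaborolane
Conditions: 24 (3 equiv), second-generation Grubbs catalyst RuCl2(=CHPh)(H2IMes)(PCy3) (5 mol %), CH2Cl2, 40 °C
Reagents that add atoms: none
Why: Olefin cross-metathesis of a styrene with an allylboronate, driven by loss of ethene; styrenyl products form with high E preference, which matters because the alkene geometry becomes the anti relationship of step 16.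

Step 16
Reactants: 25 2-{(2E)-3-[2-(benzyloxy)-5-bromo-3-methoxyphenyl]prop-2-en-1-yl}-4,4,5,5-tetramethyl-1,3,2-dioxaborolane; 26 4-(benzyloxy)-3-methoxybenzaldehyde
Product: 28 (1S,2R)-1-[4-(benzyloxy)-3-methoxyphenyl]-2-[2-(benzyloxy)-5-bromo-3-methoxyphenyl]but-3-en-1-ol, via pinacol borate ester 27 (not isolated)
Conditions: (S)-3,3'-bis(2,4,6-triisopropylphenyl)-1,1'-binaphthyl-2,2'-diyl hydrogen phosphate (5 mol %), 4 Å molecular sieves, PhMe, −30 to 0 °C; aqueous work-up
Reagents that add atoms: none
Why: Chiral phosphoric acid catalysed allylboration of an aromatic aldehyde by a γ-substituted pinacol allylboronate: the closed six-membered chair transition state places the aldehyde aryl and the E γ-aryl group equatorial and gives the anti product, and the acid, bound to a boronate oxygen and the formyl hydrogen, selects the aldehyde face, which sets the carbinol centre (1S) and with it C2.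

Step 17
Reactants: 28 (1S,2R)-1-[4-(benzyloxy)-3-methoxyphenyl]-2-[2-(benzyloxy)-5-bromo-3-methoxyphenyl]but-3-en-1-ol
Product: 30 (1S,2S)-1-[4-(benzyloxy)-3-methoxyphenyl]-2-[2-(benzyloxy)-5-bromo-3-methoxyphenyl]propane-1,3-diol, via secondary ozonide 29 (not isolated)
Conditions: O3, CH2Cl2, −78 °C, Sudan Red 7B as end-point indicator; then NaBH4 (5 equiv), EtOH, −78 to 0 °C
Reagents that add atoms: ozone, [O-][O+]=O
Why: Ozonolysis of the terminal alkene is much faster than attack on the dialkoxyarenes, and direct borohydride reduction of the ozonide gives the primary alcohol without the epimerisable α-aryl aldehyde ever being isolated. Both stereocentres are kept; the descriptor at C2 changes only because the substituent priorities change.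

Step 18
Reactants: 30 (1S,2S)-1-[4-(benzyloxy)-3-methoxyphenyl]-2-[2-(benzyloxy)-5-bromo-3-methoxyphenyl]propane-1,3-diol
Product: 31 (1S,2S)-1-[4-(benzyloxy)-3-methoxyphenyl]-2-[2-(benzyloxy)-5-bromo-3-methoxyphenyl]-1,3-bis(TBS-oxy)propane
Conditions: TBSOTf (2.6 equiv), 2,6-lutidine, CH2Cl2, 0 °C
Reagents that add atoms: tert-butyldimethylsilyl trifluoromethanesulfonate, C[Si](C)(OS(=O)(=O)C(F)(F)F)C(C)(C)C
Why: The silyl triflate silylates the hindered secondary benzylic alcohol as well as the primary one; the buffered conditions do not ionise the benzylic position.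

Step 19
Reactants: 31 (1S,2S)-1-[4-(benzyloxy)-3-methoxyphenyl]-2-[2-(benzyloxy)-5-bromo-3-methoxyphenyl]-1,3-bis(TBS-oxy)propane
Product: 33 4-(benzyloxy)-3-[(1S,2S)-1-[4-(benzyloxy)-3-methoxyphenyl]-1,3-bis(TBS-oxy)propan-2-yl]-5-methoxybenzaldehyde, via aryllithium 32 (not isolated)
Conditions: n-BuLi (1.1 equiv), THF, −78 °C; DMF (3 equiv), −78 to 0 °C; aqueous NH4Cl
Reagents that add atoms: N,N-dimethylformamide, CN(C)C=O
Why: Bromine–lithium exchange followed by formylation, as in step 9; the aryllithium is para to the benzyloxy group and has no pathway for silyl migration or elimination.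

Step 20
Reactants: 33 4-(benzyloxy)-3-[(1S,2S)-1-[4-(benzyloxy)-3-methoxyphenyl]-1,3-bis(TBS-oxy)propan-2-yl]-5-methoxybenzaldehyde
Product: 34 {4-(benzyloxy)-3-[(1S,2S)-1-[4-(benzyloxy)-3-methoxyphenyl]-1,3-bis(TBS-oxy)propan-2-yl]-5-methoxyphenyl}methanol
Conditions: NaBH4, MeOH/THF, 0 °C
Reagents that add atoms: none
Why: Borohydride reduction of an aromatic aldehyde.

Step 21
Reactants: 34 {4-(benzyloxy)-3-[(1S,2S)-1-[4-(benzyloxy)-3-methoxyphenyl]-1,3-bis(TBS-oxy)propan-2-yl]-5-methoxyphenyl}methanol
Product: 35 2-(benzyloxy)-5-(bromomethyl)-1-[(1S,2S)-1-[4-(benzyloxy)-3-methoxyphenyl]-1,3-bis(TBS-oxy)propan-2-yl]-3-methoxybenzene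
Conditions: CBr4, PPh3, CH2Cl2, 0 °C; used without storage
Reagents that add atoms: carbon tetrabromide, BrC(Br)(Br)Br
Why: Appel bromination of a primary benzylic alcohol under neutral conditions that spare the silyl ethers.

Step 22
Reactants: 20 (4R)-4-[Ar(BC)-methyl]oxolan-2-one; 35 2-(benzyloxy)-5-(bromomethyl)-1-[(1S,2S)-1-[4-(benzyloxy)-3-methoxyphenyl]-1,3-bis(TBS-oxy)propan-2-yl]-3-methoxybenzene
Product: 37 (3R,4R)-3-{4-(benzyloxy)-3-[(1S,2S)-1-[4-(benzyloxy)-3-methoxyphenyl]-1,3-bis(TBS-oxy)propan-2-yl]-5-methoxybenzyl}-4-[Ar(BC)-methyl]oxolan-2-one, via lithium enolate 36 (not isolated)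
Conditions: 20, LiN(SiMe3)2 (1.05 equiv), THF, −78 °C; then 35 (1.1 equiv), N,N'-dimethylpropyleneurea, −78 to −30 °C
Reagents that add atoms: none
Why: Alkylation of a β-substituted γ-butyrolactone enolate: the benzylic bromide approaches the planar enolate from the face opposite the β-benzyl group, so the α-centre forms trans (3R) under control of the β-centre.

Step 23
Reactants: 37 (3R,4R)-3-{4-(benzyloxy)-3-[(1S,2S)-1-[4-(benzyloxy)-3-methoxyphenyl]-1,3-bis(TBS-oxy)propan-2-yl]-5-methoxybenzyl}-4-[Ar(BC)-methyl]oxolan-2-one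
Product: 38 (3R,4R)-3-{4-(benzyloxy)-3-[(1S,2S)-1-[4-(benzyloxy)-3-methoxyphenyl]-1,3-dihydroxypropan-2-yl]-5-methoxybenzyl}-4-{[(2S,3R)-2-[4-(benzyloxy)-3-methoxyphenyl]-3-(hydroxymethyl)-7-methoxy-2,3-dihydro-1-benzofuran-5-yl]methyl}oxolan-2-one
Conditions: Bu4NF (6 equiv), AcOH (6 equiv), THF, 0 °C to rt
Reagents that add atoms: none
Why: Fluoride cleaves the three alkyl silyl ethers; acetic acid buffers the medium so that the lactone is not opened, and any epimerisation at the α-carbon returns to the stable trans lactone.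

Step 24
Reactants: 38 the tris(benzyl ether) triol of step 23
Product: 39 the target, (3R,4R)-3-{4-hydroxy-3-[(1S,2S)-1,3-dihydroxy-1-(4-hydroxy-3-methoxyphenyl)propan-2-yl]-5-methoxybenzyl}-4-{[(2S,3R)-2-(4-hydroxy-3-methoxyphenyl)-3-(hydroxymethyl)-7-methoxy-2,3-dihydro-1-benzofuran-5-yl]methyl}oxolan-2-one
Conditions: H2 (1 atm), Pd/C (10 wt %), EtOAc, rt, stopped as soon as 38 is consumed
Reagents that add atoms: none
Why: Hydrogenolysis of primary benzyl aryl ethers on palladium is fast under neutral conditions, whereas the secondary benzylic C–O bonds (the carbinol and the ring C2–O1 bond) react much more slowly without acid; the step is neutral and leaves no reagent residue with the sensitive product.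

## Compound list

1 | ferulic acid | COc1cc(/C=C/C(=O)O)ccc1O | starting material
2 | benzyl (2E)-3-[4-(benzyloxy)-3-methoxyphenyl]prop-2-enoate | COc1cc(/C=C/C(=O)OCc2ccccc2)ccc1OCc1ccccc1 | intermediate
3 | (2E)-3-[4-(benzyloxy)-3-methoxyphenyl]prop-2-en-1-ol | COc1cc(/C=C/CO)ccc1OCc1ccccc1 | intermediate
4 | (2E)-3-[4-(benzyloxy)-3-methoxyphenyl]prop-2-en-1-yl methyl carbonate | COC(=O)OC/C=C/c1ccc(OCc2ccccc2)c(OC)c1 | intermediate
5 | 4-bromo-2-methoxyphenol | COc1cc(Br)ccc1O | starting material
6 | 4-bromo-2-iodo-6-methoxyphenol | COc1cc(Br)cc(I)c1O | intermediate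
7 | lithium 4-bromo-2-iodo-6-methoxyphenoxide | COc1cc(Br)cc(I)c1O[Li] | intermediate
8 | 1-(benzyloxy)-4-[(1S)-1-(4-bromo-2-iodo-6-methoxyphenoxy)prop-2-en-1-yl]-2-methoxybenzene | C=C[C@@H](c1ccc(OCc2ccccc2)c(OC)c1)Oc1c(I)cc(Br)cc1OC | intermediate
9 | TEMPO, 2,2,6,6-tetramethylpiperidin-1-oxyl | CC1(C)CCCC(C)(C)N1[O] | starting material
10 | 1-{[(2S,3R)-2-[4-(benzyloxy)-3-methoxyphenyl]-5-bromo-7-methoxy-2,3-dihydro-1-benzofuran-3-yl]methoxy}-2,2,6,6-tetramethylpiperidine | Brc1cc(OC)c2c(c1)[C@H](CON1C(C)(C)CCCC1(C)C)[C@@H](c1ccc(OCc3ccccc3)c(OC)c1)O2 | intermediate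
11 | [(2S,3R)-2-[4-(benzyloxy)-3-methoxyphenyl]-5-bromo-7-methoxy-2,3-dihydro-1-benzofuran-3-yl]methanol | Brc1cc(OC)c2c(c1)[C@H](CO)[C@@H](c1ccc(OCc3ccccc3)c(OC)c1)O2 | intermediate
12 | {[(2S,3R)-2-[4-(benzyloxy)-3-methoxyphenyl]-5-bromo-7-methoxy-2,3-dihydro-1-benzofuran-3-yl]methoxy}(tert-butyl)dimethylsilane | Brc1cc(OC)c2c(c1)[C@H](CO[Si](C)(C)C(C)(C)C)[C@@H](c1ccc(OCc3ccccc3)c(OC)c1)O2 | intermediate
13 | 5-lithio derivative of 12, Ar(BC)–Li | [Li]c1cc(OC)c2c(c1)[C@H](CO[Si](C)(C)C(C)(C)C)[C@@H](c1ccc(OCc3ccccc3)c(OC)c1)O2 | intermediate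
14 | (2S,3R)-2-[4-(benzyloxy)-3-methoxyphenyl]-3-[(TBS-oxy)methyl]-7-methoxy-2,3-dihydro-1-benzofuran-5-carbaldehyde | O=Cc1cc(OC)c2c(c1)[C@H](CO[Si](C)(C)C(C)(C)C)[C@@H](c1ccc(OCc3ccccc3)c(OC)c1)O2 | intermediate
15 | dimethyl succinate | COC(=O)CCC(=O)OC | starting material
16 | methyl 2-Ar(BC)-5-oxooxolane-3-carboxylate (paraconic ester, mixture at the two new centres) | COC(=O)C1CC(=O)OC1c1cc(OC)c2c(c1)[C@H](CO[Si](C)(C)C(C)(C)C)[C@@H](c1ccc(OCc3ccccc3)c(OC)c1)O2 | intermediate
17 | (3E)-4-Ar(BC)-3-(methoxycarbonyl)but-3-enoic acid | OC(=O)C/C(C(=O)OC)=C\c1cc(OC)c2c(c1)[C@H](CO[Si](C)(C)C(C)(C)C)[C@@H](c1ccc(OCc3ccccc3)c(OC)c1)O2 | intermediate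
18 | (3R)-4-Ar(BC)-3-(methoxycarbonyl)butanoic acid | COC(=O)[C@@H](CC(=O)O)Cc1cc(OC)c2c(c1)[C@H](CO[Si](C)(C)C(C)(C)C)[C@@H](c1ccc(OCc3ccccc3)c(OC)c1)O2 | intermediate
19 | (3R)-4-Ar(BC)-3-(hydroxymethyl)butanoic acid | OC[C@@H](CC(=O)O)Cc1cc(OC)c2c(c1)[C@H](CO[Si](C)(C)C(C)(C)C)[C@@H](c1ccc(OCc3ccccc3)c(OC)c1)O2 | intermediate
20 | (4R)-4-[Ar(BC)-methyl]oxolan-2-one | C1C(=O)OC[C@@H]1Cc1cc(OC)c2c(c1)[C@H](CO[Si](C)(C)C(C)(C)C)[C@@H](c1ccc(OCc3ccccc3)c(OC)c1)O2 | intermediate
21 | 5-bromo-2-hydroxy-3-methoxybenzaldehyde | COc1cc(Br)cc(C=O)c1O | starting material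
22 | 2-(benzyloxy)-5-bromo-3-methoxybenzaldehyde | COc1cc(Br)cc(C=O)c1OCc1ccccc1 | intermediate
23 | 2-(benzyloxy)-5-bromo-1-ethenyl-3-methoxybenzene | COc1cc(Br)cc(C=C)c1OCc1ccccc1 | intermediate
24 | allylboronic acid pinacol ester | C=CCB1OC(C)(C)C(C)(C)O1 | starting material
25 | 2-{(2E)-3-[2-(benzyloxy)-5-bromo-3-methoxyphenyl]prop-2-en-1-yl}-4,4,5,5-tetramethyl-1,3,2-dioxaborolane | COc1cc(Br)cc(/C=C/CB2OC(C)(C)C(C)(C)O2)c1OCc1ccccc1 | intermediate
26 | 4-(benzyloxy)-3-methoxybenzaldehyde | COc1cc(C=O)ccc1OCc1ccccc1 | starting material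
27 | pinacol borate ester of 28 | COc1cc([C@@H](OB2OC(C)(C)C(C)(C)O2)[C@H](C=C)c2cc(Br)cc(OC)c2OCc2ccccc2)ccc1OCc1ccccc1 | intermediate
28 | (1S,2R)-1-[4-(benzyloxy)-3-methoxyphenyl]-2-[2-(benzyloxy)-5-bromo-3-methoxyphenyl]but-3-en-1-ol | COc1cc([C@@H](O)[C@H](C=C)c2cc(Br)cc(OC)c2OCc2ccccc2)ccc1OCc1ccccc1 | intermediate
29 | secondary ozonide (1,2,4-trioxolane) of 28 | COc1cc([C@@H](O)[C@H](C2OCOO2)c2cc(Br)cc(OC)c2OCc2ccccc2)ccc1OCc1ccccc1 | intermediate
30 | (1S,2S)-1-[4-(benzyloxy)-3-methoxyphenyl]-2-[2-(benzyloxy)-5-bromo-3-methoxyphenyl]propane-1,3-diol | COc1cc([C@@H](O)[C@H](CO)c2cc(Br)cc(OC)c2OCc2ccccc2)ccc1OCc1ccccc1 | intermediate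
31 | (1S,2S)-1-[4-(benzyloxy)-3-methoxyphenyl]-2-[2-(benzyloxy)-5-bromo-3-methoxyphenyl]-1,3-bis(TBS-oxy)propane | COc1cc([C@@H](O[Si](C)(C)C(C)(C)C)[C@H](CO[Si](C)(C)C(C)(C)C)c2cc(Br)cc(OC)c2OCc2ccccc2)ccc1OCc1ccccc1 | intermediate
32 | 5-lithio derivative of 31 | COc1cc([C@@H](O[Si](C)(C)C(C)(C)C)[C@H](CO[Si](C)(C)C(C)(C)C)c2cc([Li])cc(OC)c2OCc2ccccc2)ccc1OCc1ccccc1 | intermediate
33 | 4-(benzyloxy)-3-[(1S,2S)-1-[4-(benzyloxy)-3-methoxyphenyl]-1,3-bis(TBS-oxy)propan-2-yl]-5-methoxybenzaldehyde | COc1cc([C@@H](O[Si](C)(C)C(C)(C)C)[C@H](CO[Si](C)(C)C(C)(C)C)c2cc(C=O)cc(OC)c2OCc2ccccc2)ccc1OCc1ccccc1 | intermediate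
34 | {4-(benzyloxy)-3-[(1S,2S)-1-[4-(benzyloxy)-3-methoxyphenyl]-1,3-bis(TBS-oxy)propan-2-yl]-5-methoxyphenyl}methanol | COc1cc([C@@H](O[Si](C)(C)C(C)(C)C)[C@H](CO[Si](C)(C)C(C)(C)C)c2cc(CO)cc(OC)c2OCc2ccccc2)ccc1OCc1ccccc1 | intermediate
35 | 2-(benzyloxy)-5-(bromomethyl)-1-[(1S,2S)-1-[4-(benzyloxy)-3-methoxyphenyl]-1,3-bis(TBS-oxy)propan-2-yl]-3-methoxybenzene | COc1cc([C@@H](O[Si](C)(C)C(C)(C)C)[C@H](CO[Si](C)(C)C(C)(C)C)c2cc(CBr)cc(OC)c2OCc2ccccc2)ccc1OCc1ccccc1 | intermediate
36 | lithium enolate of 20 | [Li]OC1=C[C@H](CO1)Cc1cc(OC)c2c(c1)[C@H](CO[Si](C)(C)C(C)(C)C)[C@@H](c1ccc(OCc3ccccc3)c(OC)c1)O2 | intermediate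
37 | (3R,4R)-3-{4-(benzyloxy)-3-[(1S,2S)-1-[4-(benzyloxy)-3-methoxyphenyl]-1,3-bis(TBS-oxy)propan-2-yl]-5-methoxybenzyl}-4-[Ar(BC)-methyl]oxolan-2-one | COc1cc([C@@H](O[Si](C)(C)C(C)(C)C)[C@H](CO[Si](C)(C)C(C)(C)C)c2cc(C[C@H]3C(=O)OC[C@@H]3Cc3cc(OC)c4c(c3)[C@H](CO[Si](C)(C)C(C)(C)C)[C@@H](c3ccc(OCc5ccccc5)c(OC)c3)O4)cc(OC)c2OCc2ccccc2)ccc1OCc1ccccc1 | intermediate
38 | tris(benzyl ether) of the target | COc1cc([C@@H](O)[C@H](CO)c2cc(C[C@H]3C(=O)OC[C@@H]3Cc3cc(OC)c4c(c3)[C@H](CO)[C@@H](c3ccc(OCc5ccccc5)c(OC)c3)O4)cc(OC)c2OCc2ccccc2)ccc1OCc1ccccc1 | intermediate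
39 | CNP0186558.2 | COc1cc([C@@H](O)[C@H](CO)c2cc(C[C@H]3C(=O)OC[C@@H]3Cc3cc(OC)c4c(c3)[C@H](CO)[C@@H](c3ccc(O)c(OC)c3)O4)cc(OC)c2O)ccc1O | target

## Step count and least certain steps

Total step count: 24. Longest linear sequence: 14 steps (steps 1–3, 5–12 and 22–24).

**Step 6 (key step).** The most likely failure is incomplete stereocontrol at C3. The chair preference of a flattened aryl-radical transition state is moderate, so some cis isomer should form alongside the trans product. Lesser risks are capture of the aryl radical by the nitroxide before it cyclises and hydrogen transfer to the primary radical. The cis isomer cannot be repaired by epimerising C2, because that would lead into the enantiomeric trans series, so it has to be removed by chromatography.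

Fallback, from 6 back to 11, by carbenoid C–H insertion:
- Phenol 6 is alkylated with commercial 4-(benzyloxy)-3-methoxybenzyl chloride (K2CO3, DMF) to give 1-(benzyloxy)-4-[(4-bromo-2-iodo-6-methoxyphenoxy)methyl]-2-methoxybenzene F1.
- The iodide is coupled selectively with the Reformatsky reagent BrZnCH2CO2Me under Pd(dba)2 and a bulky phosphine to give methyl 2-{2-[(4-benzyloxy-3-methoxybenzyl)oxy]-5-bromo-3-methoxyphenyl}acetate F2.
- Diazo transfer (4-acetamidobenzenesulfonyl azide, DBU) gives methyl 2-{2-[(4-benzyloxy-3-methoxybenzyl)oxy]-5-bromo-3-methoxyphenyl}-2-diazoacetate F3.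
- A chiral dirhodium tetracarboxylate such as Rh2(R-PTTL)4 (antipode chosen for 2S) inserts the carbenoid into the benzylic C–H bond of the ether and gives methyl (2S,3R)-cis-2-[4-(benzyloxy)-3-methoxyphenyl]-5-bromo-7-methoxy-2,3-dihydro-1-benzofuran-3-carboxylate F4.
- NaOMe in MeOH epimerises the ester-bearing carbon to methyl (2S,3S)-trans-2-[4-(benzyloxy)-3-methoxyphenyl]-5-bromo-7-methoxy-2,3-dihydro-1-benzofuran-3-carboxylate F5.
- LiBH4 reduces the ester to alcohol 11.

**Step 5.** The most likely failure is loss of branched selectivity and of enantiopurity. The product is an electron-rich benzylic allylic ether of a fairly acidic phenol and can re-ionise on the catalyst, and the 2,6-disubstituted aryloxide attacks slowly.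

Fallback, from 26 back to 8:
- Vinylmagnesium bromide adds to aldehyde 26 to give racemic 1-[4-(benzyloxy)-3-methoxyphenyl]prop-2-en-1-ol F6.
- Immobilised Candida antarctica lipase B with vinyl acetate should acylate the R enantiomer to (1R)-1-[4-(benzyloxy)-3-methoxyphenyl]prop-2-en-1-yl acetate F7, which is separated from the unreacted alcohol.
- K2CO3 in MeOH frees (1R)-1-[4-(benzyloxy)-3-methoxyphenyl]prop-2-en-1-ol F8.
- A Mitsunobu reaction with phenol 6 (PPh3, diisopropyl azodicarboxylate, PhMe, −20 °C) inverts the centre and gives 8.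

**Step 16.** The most likely failure is insufficient facial selectivity. A γ-aryl allylboronate is less nucleophilic than a crotylboronate, so the reaction may have to be warmed to where the uncatalysed pathway competes. The anti relationship is not at risk, because it follows from the alkene geometry.

Fallback, from 25 and 26 back to 28:
- Boronate 25 and aldehyde 26 are combined without catalyst (PhMe, rt to 40 °C) to give the racemic anti alcohol, rac-(1S*,2R*)-1-[4-(benzyloxy)-3-methoxyphenyl]-2-[2-(benzyloxy)-5-bromo-3-methoxyphenyl]but-3-en-1-ol F9.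
- Acylative kinetic resolution with a chiral isothiourea acyl-transfer catalyst and isobutyric anhydride (antipode chosen to acylate the 1R enantiomer) converts the unwanted enantiomer into (1R,2S)-1-[4-(benzyloxy)-3-methoxyphenyl]-2-[2-(benzyloxy)-5-bromo-3-methoxyphenyl]but-3-en-1-yl 2-methylpropanoate F10 and leaves 28.

**Step 22.** The most likely failure is slow alkylation. The bulky, electron-rich benzylic bromide may ionise and decompose before the enolate captures it, and excess enolate would lead to double alkylation.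

Fallback, from 20 and 33 back to 37:
- The enolate 36 is added to aldehyde 33 to give the aldol adduct, (4R)-3-{[4-(benzyloxy)-3-[(1S,2S)-1-[4-(benzyloxy)-3-methoxyphenyl]-1,3-bis(TBS-oxy)propan-2-yl]-5-methoxyphenyl](hydroxy)methyl}-4-[Ar(BC)-methyl]oxolan-2-one F11.
- Mesylation (MsCl, Et3N) gives the methanesulfonate of the aldol adduct F12.
- Elimination with DBU gives the (3E)-3-arylidene lactone, (3E,4R)-3-{4-(benzyloxy)-3-[(1S,2S)-1-[4-(benzyloxy)-3-methoxyphenyl]-1,3-bis(TBS-oxy)propan-2-yl]-5-methoxybenzylidene}-4-[Ar(BC)-methyl]oxolan-2-one F13.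
- Conjugate reduction with NaBH4 and NiCl2·6H2O (MeOH/THF, 0 °C) gives 37 mixed with its cis epimer, the (3S,4R)-lactone F14.
- DBU in PhMe equilibrates the mixture to the trans lactone 37.

**Step 24.** The most likely failure is over-reduction. The free carbinol of the diol unit and the C2–O1 bond of the dihydrobenzofuran are both secondary benzylic C–O bonds and can undergo hydrogenolysis if the reaction runs on.

Fallback, from 37 back to 39, with the order of the two deprotections reversed:
- Hydrogenolysis (H2, Pd/C, EtOAc) is run on 37, where the carbinol is still a silyl ether, to give the triphenol tris(silyl ether), (3R,4R)-3-{4-hydroxy-3-[(1S,2S)-1-(4-hydroxy-3-methoxyphenyl)-1,3-bis(TBS-oxy)propan-2-yl]-5-methoxybenzyl}-4-{[(2S,3R)-2-(4-hydroxy-3-methoxyphenyl)-3-[(TBS-oxy)methyl]-7-methoxy-2,3-dihydro-1-benzofuran-5-yl]methyl}oxolan-2-one F15.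
- Buffered desilylation (Bu4NF, AcOH, THF) gives 39.

## Further compounds

F1 | step 6 | 1-(benzyloxy)-4-[(4-bromo-2-iodo-6-methoxyphenoxy)methyl]-2-methoxybenzene | COc1cc(COc2c(I)cc(Br)cc2OC)ccc1OCc1ccccc1
F2 | step 6 | methyl 2-{2-[(4-benzyloxy-3-methoxybenzyl)oxy]-5-bromo-3-methoxyphenyl}acetate | COC(=O)Cc1cc(Br)cc(OC)c1OCc1ccc(OCc2ccccc2)c(OC)c1
F3 | step 6 | methyl 2-{2-[(4-benzyloxy-3-methoxybenzyl)oxy]-5-bromo-3-methoxyphenyl}-2-diazoacetate | COC(=O)C(=[N+]=[N-])c1cc(Br)cc(OC)c1OCc1ccc(OCc2ccccc2)c(OC)c1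
F4 | step 6 | methyl (2S,3R)-cis-2-[4-(benzyloxy)-3-methoxyphenyl]-5-bromo-7-methoxy-2,3-dihydro-1-benzofuran-3-carboxylate | Brc1cc(OC)c2c(c1)[C@@H](C(=O)OC)[C@@H](c1ccc(OCc3ccccc3)c(OC)c1)O2
F5 | step 6 | methyl (2S,3S)-trans-2-[4-(benzyloxy)-3-methoxyphenyl]-5-bromo-7-methoxy-2,3-dihydro-1-benzofuran-3-carboxylate | Brc1cc(OC)c2c(c1)[C@H](C(=O)OC)[C@@H](c1ccc(OCc3ccccc3)c(OC)c1)O2
F6 | step 5 | racemic 1-[4-(benzyloxy)-3-methoxyphenyl]prop-2-en-1-ol | C=CC(O)c1ccc(OCc2ccccc2)c(OC)c1
F7 | step 5 | (1R)-1-[4-(benzyloxy)-3-methoxyphenyl]prop-2-en-1-yl acetate | C=C[C@@H](OC(C)=O)c1ccc(OCc2ccccc2)c(OC)c1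
F8 | step 5 | (1R)-1-[4-(benzyloxy)-3-methoxyphenyl]prop-2-en-1-ol | C=C[C@@H](O)c1ccc(OCc2ccccc2)c(OC)c1
F9 | step 16 | rac-(1S*,2R*)-1-[4-(benzyloxy)-3-methoxyphenyl]-2-[2-(benzyloxy)-5-bromo-3-methoxyphenyl]but-3-en-1-ol | COc1cc([C@@H](O)[C@H](C=C)c2cc(Br)cc(OC)c2OCc2ccccc2)ccc1OCc1ccccc1.COc1cc([C@H](O)[C@@H](C=C)c2cc(Br)cc(OC)c2OCc2ccccc2)ccc1OCc1ccccc1
F10 | step 16 | (1R,2S)-1-[4-(benzyloxy)-3-methoxyphenyl]-2-[2-(benzyloxy)-5-bromo-3-methoxyphenyl]but-3-en-1-yl 2-methylpropanoate | COc1cc([C@H](OC(=O)C(C)C)[C@@H](C=C)c2cc(Br)cc(OC)c2OCc2ccccc2)ccc1OCc1ccccc1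
F11 | step 22 | (4R)-3-{[4-(benzyloxy)-3-[(1S,2S)-1-[4-(benzyloxy)-3-methoxyphenyl]-1,3-bis(TBS-oxy)propan-2-yl]-5-methoxyphenyl](hydroxy)methyl}-4-[Ar(BC)-methyl]oxolan-2-one | COc1cc([C@@H](O[Si](C)(C)C(C)(C)C)[C@H](CO[Si](C)(C)C(C)(C)C)c2cc(C(O)C3C(=O)OC[C@@H]3Cc3cc(OC)c4c(c3)[C@H](CO[Si](C)(C)C(C)(C)C)[C@@H](c3ccc(OCc5ccccc5)c(OC)c3)O4)cc(OC)c2OCc2ccccc2)ccc1OCc1ccccc1
F12 | step 22 | methanesulfonate of F11 | COc1cc([C@@H](O[Si](C)(C)C(C)(C)C)[C@H](CO[Si](C)(C)C(C)(C)C)c2cc(C(OS(C)(=O)=O)C3C(=O)OC[C@@H]3Cc3cc(OC)c4c(c3)[C@H](CO[Si](C)(C)C(C)(C)C)[C@@H](c3ccc(OCc5ccccc5)c(OC)c3)O4)cc(OC)c2OCc2ccccc2)ccc1OCc1ccccc1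
F13 | step 22 | (3E,4R)-3-{4-(benzyloxy)-3-[(1S,2S)-1-[4-(benzyloxy)-3-methoxyphenyl]-1,3-bis(TBS-oxy)propan-2-yl]-5-methoxybenzylidene}-4-[Ar(BC)-methyl]oxolan-2-one | COc1cc([C@@H](O[Si](C)(C)C(C)(C)C)[C@H](CO[Si](C)(C)C(C)(C)C)c2cc(/C=C3/C(=O)OC[C@@H]3Cc3cc(OC)c4c(c3)[C@H](CO[Si](C)(C)C(C)(C)C)[C@@H](c3ccc(OCc5ccccc5)c(OC)c3)O4)cc(OC)c2OCc2ccccc2)ccc1OCc1ccccc1
F14 | step 22 | (3S,4R)-cis epimer of 37 | COc1cc([C@@H](O[Si](C)(C)C(C)(C)C)[C@H](CO[Si](C)(C)C(C)(C)C)c2cc(C[C@@H]3C(=O)OC[C@@H]3Cc3cc(OC)c4c(c3)[C@H](CO[Si](C)(C)C(C)(C)C)[C@@H](c3ccc(OCc5ccccc5)c(OC)c3)O4)cc(OC)c2OCc2ccccc2)ccc1OCc1ccccc1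
F15 | step 24 | triphenol tris(silyl ether) of the target | COc1cc([C@@H](O[Si](C)(C)C(C)(C)C)[C@H](CO[Si](C)(C)C(C)(C)C)c2cc(C[C@H]3C(=O)OC[C@@H]3Cc3cc(OC)c4c(c3)[C@H](CO[Si](C)(C)C(C)(C)C)[C@@H](c3ccc(O)c(OC)c3)O4)cc(OC)c2O)ccc1O
A1 | alternative 1 | anti 1,2-diaryl-3-silyloxypropyl pinacol boronic ester | COc1cc([C@@H](B2OC(C)(C)C(C)(C)O2)[C@H](CO[Si](C)(C)C(C)(C)C)c2cc(C(=O)OC)cc(OC)c2OCc2ccccc2)ccc1OCc1ccccc1
A2 | alternative 1 | (Z)-3-(tert-butyldimethylsilyloxy)prop-1-enyl pinacol boronate | CC(C)(C)[Si](C)(C)OC/C=C\B1OC(C)(C)C(C)(C)O1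
A3 | alternative 1 | 4-(benzyloxy)-3-methoxyphenyllithium | [Li]c1ccc(OCc2ccccc2)c(OC)c1
A4 | alternative 1 | methyl 4-(benzyloxy)-3-methoxy-5-(trifluoromethylsulfonyloxy)benzoate | COC(=O)c1cc(OC)c(OCc2ccccc2)c(OS(=O)(=O)C(F)(F)F)c1
A5 | alternative 2 | (4R)-4-{[(2S,3R)-2-(4-hydroxy-3-methoxyphenyl)-3-(hydroxymethyl)-7-methoxy-2,3-dihydro-1-benzofuran-5-yl]methyl}oxolan-2-one | C1C(=O)OC[C@@H]1Cc1cc(OC)c2c(c1)[C@H](CO)[C@@H](c1ccc(O)c(OC)c1)O2
A6 | alternative 2 | 3-{[(2S,3R)-2-(4-hydroxy-3-methoxyphenyl)-3-(hydroxymethyl)-7-methoxy-2,3-dihydro-1-benzofuran-5-yl]methyl}cyclobutan-1-one | O=C1CC(Cc2cc(OC)c3c(c2)[C@H](CO)[C@@H](c2ccc(O)c(OC)c2)O3)C1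
A7 | alternative 3 | (2S,3R)-5-bromo-2-(4-hydroxy-3-methoxyphenyl)-7-methoxy-3-[(tert-butyldimethylsilyloxy)methyl]-2,3-dihydro-1-benzofuran | Brc1cc(OC)c2c(c1)[C@H](CO[Si](C)(C)C(C)(C)C)[C@@H](c1ccc(O)c(OC)c1)O2
A8 | alternative 3 | (2R)-2-(5-bromo-2-hydroxy-3-methoxyphenyl)-3-(tert-butyldimethylsilyloxy)-1-(4-hydroxy-3-methoxyphenyl)propan-1-ol, both C1 epimers | COc1cc(C(O)[C@@H](CO[Si](C)(C)C(C)(C)C)c2cc(Br)cc(OC)c2O)ccc1O
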